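**Retrosynthetic overview**
- The chalcone is made last: Friedel–Crafts acylation at C-8 with a C3 acid chloride, Heck arylation with 4-iodophenol, then one global deprotection.
- The C-2 aryl group comes from a new trans-selective Friedel–Crafts arylation of a 4-substituted chroman-2-ol (lactol) with silyl-protected phenol.
- The pyran ring and C-4 come from an iminium-catalysed Friedel–Crafts alkylation/hemiacetalisation of a 3,5-dioxygenated phenol with an enal. This is the only ring that is built; the four benzene rings are bought.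
- The enal comes from cross-metathesis of a homoallylic acetate. Its carbinol centre and the adjoining C–C bond are made in the key step, a stereospecific 1,2-shift of an arylethyl group from boron to carbon (lithiation–borylation).
- The ring A phenol comes from anisole by double meta C–H borylation/oxidation and mono-acylation.

Assumption: the tert-butyldimethylsilyl ethers of 4-bromophenol and of phenol are bought as such.

Abbreviations: TBS = tert-butyldimethylsilyl; Piv = pivaloyl (2,2-dimethylpropanoyl); Bpin = 4,4,5,5-tetramethyl-1,3,2-dioxaborolan-2-yl.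

Step 1
Reactants: 1 anisole
Product: 3 5-methoxybenzene-1,3-diol, via diboryl anisole 2 (not isolated)
Conditions: B2pin2 (2.5 equiv), [Ir(OMe)(cod)]2 (1.5 mol%), 4,4'-di-tert-butyl-2,2'-bipyridine (3 mol%), THF, 80 °C; then 30% H2O2, THF–H2O, 0 °C to rt
Reagents that add atoms: bis(pinacolato)diboron, CC1(C)OB(OC1(C)C)B1OC(C)(C)C(C)(C)O1 (boryl groups of 2); hydrogen peroxide, OO (oxygen of 3)
Why: Iridium-catalysed C–H borylation is sterically controlled, so both positions meta to OMe are borylated (the para-monoborylated by-product is removed after oxidation), and oxidation of the two C–B bonds gives the symmetric diol; one-pot C–H borylation/oxidation.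

Step 2
Reactants: 3 5-methoxybenzene-1,3-diol
Product: 4 3-hydroxy-5-methoxyphenyl pivalate
Conditions: PivCl (1.0 equiv), Et3N, CH2Cl2, −20 °C
Reagents that add atoms: pivaloyl chloride, CC(C)(C)C(Cl)=O
Why: Statistical mono-esterification of a symmetric diol has no regiochemical issue (diol and diester are recycled), and the ester turns O-5 into a weak donor for the later C-alkylation; acylation of a phenol.

Step 3
Reactants: 5 but-3-en-1-ol
Product: 6 but-3-en-1-yl N,N-di(propan-2-yl)carbamate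
Conditions: i-Pr2NC(O)Cl, Et3N, CH2Cl2, reflux
Reagents that add atoms: N,N-diisopropylcarbamoyl chloride, CC(C)N(C(C)C)C(Cl)=O
Why: Carbamoylation of the primary alcohol installs the group that directs α-lithiation and later serves as leaving group; Hoppe carbamate formation.

Step 4
Reactants: 7 (4-bromophenoxy)(tert-butyl)dimethylsilane; 8 ethene
Product: 9 tert-butyl(4-ethenylphenoxy)dimethylsilane
Conditions: ethene (8 bar), Pd(OAc)2 (1 mol%), P(o-tol)3 (2 mol%), Et3N, MeCN, 100 °C
Reagents that add atoms: none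
Why: Aryl bromides are vinylated cleanly by ethene under pressure, which suppresses the second arylation; Mizoroki–Heck reaction.

Step 5
Reactants: 9 tert-butyl(4-ethenylphenoxy)dimethylsilane
Product: 10 tert-butyldimethyl{4-[2-(Bpin)ethyl]phenoxy}silane
Conditions: pinacolborane, [Ir(cod)Cl]2 (1.5 mol%), dppe (3 mol%), CH2Cl2, rt
Reagents that add atoms: pinacolborane, B1OC(C)(C)C(C)(C)O1
Why: The iridium/diphosphine catalyst gives the linear boronic ester from vinylarenes; anti-Markovnikov catalytic hydroboration.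

Step 6
Reactants: 6 but-3-en-1-yl N,N-di(propan-2-yl)carbamate; 10 tert-butyldimethyl{4-[2-(Bpin)ethyl]phenoxy}silane
Product: 13 (3R)-1-[4-(TBSO)phenyl]hex-5-en-3-ol, via lithiated carbamate 11 (not isolated), via boronic ester 12 (not isolated)
Conditions: 6 (1.3 equiv), s-BuLi, (+)-sparteine, Et2O, −78 °C, 5 h; 10, −78 °C, then reflux 16 h; NaBO3·4H2O, THF–H2O, rt
Reagents that add atoms: sec-butyllithium, [Li]C(C)CC (lithium of 11); sodium perborate, [Na+].[O-]B1OO1 (oxygen of 13)
Why: (+)-Sparteine-directed deprotonation gives the configurationally stable (R)-lithio carbamate, which is borylated with retention; the arylethyl group then migrates from boron to carbon with inversion and loss of carbamate (stereospecific 1,2-metallate shift) and oxidation with retention gives the (R)-alcohol; Hoppe–Aggarwal lithiation–borylation.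

Step 7
Reactants: 13 (3R)-1-[4-(TBSO)phenyl]hex-5-en-3-ol
Product: 14 (3R)-1-[4-(TBSO)phenyl]hex-5-en-3-yl acetate
Conditions: Ac2O, pyridine, DMAP (5 mol%), CH2Cl2, rt
Reagents that add atoms: acetic anhydride, CC(=O)OC(C)=O
Why: The carbinol must be masked so that only the phenol oxygen can close the pyran ring later, and an acetate survives the Lewis-acid steps; acylation.

Step 8
Reactants: 14 (3R)-1-[4-(TBSO)phenyl]hex-5-en-3-yl acetate; 15 (2E)-but-2-enal
Product: 16 (3R,5E)-1-[4-(TBSO)phenyl]-7-oxohept-5-en-3-yl acetate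
Conditions: 15 (5 equiv), second-generation Hoveyda–Grubbs catalyst (3 mol%), CH2Cl2, 40 °C
Reagents that add atoms: none
Why: A terminal alkene and crotonaldehyde give the E-enal selectively with loss of propene; olefin cross-metathesis.

Step 9
Reactants: 4 3-hydroxy-5-methoxyphenyl pivalate; 16 (3R,5E)-1-[4-(TBSO)phenyl]-7-oxohept-5-en-3-yl acetate
Product: 17 (4S)-4-{(2R)-2-acetoxy-4-[4-(TBSO)phenyl]butyl}-2-hydroxy-7-methoxy-3,4-dihydro-2H-chromen-5-yl pivalate (both C-2 epimers)
Conditions: (R)-α,α-diphenylprolinol trimethylsilyl ether (20 mol%), PhCO2H (20 mol%), toluene, 0 °C to rt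
Reagents that add atoms: none
Why: The iminium ion of 16 is shielded on one face by the catalyst, so the phenol carbon ortho to OH and para to OMe (the other ortho site is only para to the weakly donating pivalate) adds to the β-carbon from the open face to set C-4 as S, and the phenol OH then closes the lactol; organocatalytic Friedel–Crafts alkylation/hemiacetalisation.

Step 10
Reactants: 17 lactol (as above); 18 tert-butyldimethyl(phenoxy)silane
Product: 19 (2R,4S)-4-{(2R)-2-acetoxy-4-[4-(TBSO)phenyl]butyl}-7-methoxy-2-[4-(TBSO)phenyl]-3,4-dihydro-2H-chromen-5-yl pivalate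
Conditions: 18 (5 equiv), Sc(OTf)3 (10 mol%), 4 Å molecular sieves, CH2Cl2, −20 to 0 °C
Reagents that add atoms: none
Why: Proposed new method: Sc(OTf)3 ionises the lactol to the 4-substituted chroman-2-ylium ion, whose C-4 chain sits pseudoaxial to avoid the peri 5-OPiv group, so the para carbon of the silyl phenyl ether attacks C-2 from the opposite face to give the 2,4-trans flavan (2R), and reversible ionisation of the 4-silyloxybenzylic C–O bond lets any cis isomer drift to the more stable trans isomer (aryl equatorial, C-4 chain axial); the closest known reactions are Lewis-acid Friedel–Crafts C-arylations of lactol-derived oxocarbenium ions (aryl C-glycoside synthesis) and stereoelectronically controlled additions to six-membered oxocarbenium ions, not yet shown for 4-substituted chroman-2-ols with a simple mono-oxygenated arene.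

Step 11
Reactants: 19 flavan (as above); 20 3-chloropropanoyl chloride
Product: 21 (2R,4S)-4-{(2R)-2-acetoxy-4-[4-(TBSO)phenyl]butyl}-8-(3-chloropropanoyl)-7-methoxy-2-[4-(TBSO)phenyl]-3,4-dihydro-2H-chromen-5-yl pivalate
Conditions: 20 (1.3 equiv), Bi(OTf)3 (10 mol%), CH2Cl2, 0 °C
Reagents that add atoms: none
Why: Ring A is by far the most electron-rich arene, and C-8 (between OMe and the tied-back ring oxygen) is less hindered than C-6 (between OMe and the bulky, inductively deactivating pivalate), as in the C-8-selective substitution of 5,7-dioxygenated flavans; Friedel–Crafts acylation.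

Step 12
Reactants: 21 β-chloro ketone (as above); 22 4-iodophenol
Product: 24 (2R,4S)-4-{(2R)-2-acetoxy-4-[4-(TBSO)phenyl]butyl}-8-[(2E)-3-(4-hydroxyphenyl)prop-2-enoyl]-7-methoxy-2-[4-(TBSO)phenyl]-3,4-dihydro-2H-chromen-5-yl pivalate, via vinyl ketone 23 (not isolated)
Conditions: 22 (1.5 equiv), Pd(OAc)2 (5 mol%), Et3N (4 equiv), DMF, 80 °C
Reagents that add atoms: none
Why: Et3N eliminates HCl to give the aryl vinyl ketone, which is arylated by 4-iodophenol with syn-insertion/syn-β-hydride elimination to the E-enone; Mizoroki–Heck reaction.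

Step 13
Reactants: 24 protected chalcone (as above)
Product: 25 (2E)-1-{(2R,4S)-5-hydroxy-4-[(2R)-2-hydroxy-4-(4-hydroxyphenyl)butyl]-2-(4-hydroxyphenyl)-7-methoxy-3,4-dihydro-2H-chromen-8-yl}-3-(4-hydroxyphenyl)prop-2-en-1-one (target)
Conditions: K2CO3 (6 equiv), MeOH, 0 °C to rt; aqueous NH4Cl
Reagents that add atoms: none
Why: Base-mediated methanolysis removes the acetate, the aryl pivalate and both aryl silyl ethers at or below room temperature without touching the enone or the three stereocentres; transesterification/desilylation.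

**Compound list**
1 | anisole | COc1ccccc1 | starting material
2 | 3,5-bis(Bpin)anisole | COc1cc(B2OC(C)(C)C(C)(C)O2)cc(B2OC(C)(C)C(C)(C)O2)c1 | intermediate (not isolated)
3 | 5-methoxybenzene-1,3-diol | COc1cc(O)cc(O)c1 | intermediate
4 | 3-hydroxy-5-methoxyphenyl pivalate | COc1cc(O)cc(OC(=O)C(C)(C)C)c1 | intermediate
5 | but-3-en-1-ol | OCCC=C | starting material
6 | but-3-en-1-yl N,N-di(propan-2-yl)carbamate | C=CCCOC(=O)N(C(C)C)C(C)C | intermediate
7 | (4-bromophenoxy)(tert-butyl)dimethylsilane | CC(C)(C)[Si](C)(C)Oc1ccc(Br)cc1 | starting material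
8 | ethene | C=C | starting material
9 | tert-butyl(4-ethenylphenoxy)dimethylsilane | C=Cc1ccc(O[Si](C)(C)C(C)(C)C)cc1 | intermediate
10 | tert-butyldimethyl{4-[2-(Bpin)ethyl]phenoxy}silane | CC(C)(C)[Si](C)(C)Oc1ccc(CCB2OC(C)(C)C(C)(C)O2)cc1 | intermediate
11 | (1R)-1-lithiobut-3-en-1-yl N,N-di(propan-2-yl)carbamate (sparteine complex) | C=CC[C@@H]([Li])OC(=O)N(C(C)C)C(C)C | intermediate (not isolated)
12 | tert-butyldimethyl{4-[(3R)-3-(Bpin)hex-5-en-1-yl]phenoxy}silane | C=CC[C@H](B1OC(C)(C)C(C)(C)O1)CCc1ccc(O[Si](C)(C)C(C)(C)C)cc1 | intermediate (not isolated)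
13 | (3R)-1-[4-(TBSO)phenyl]hex-5-en-3-ol | C=CC[C@H](O)CCc1ccc(O[Si](C)(C)C(C)(C)C)cc1 | intermediate
14 | (3R)-1-[4-(TBSO)phenyl]hex-5-en-3-yl acetate | C=CC[C@H](OC(C)=O)CCc1ccc(O[Si](C)(C)C(C)(C)C)cc1 | intermediate
15 | (2E)-but-2-enal | C/C=C/C=O | starting material
16 | (3R,5E)-1-[4-(TBSO)phenyl]-7-oxohept-5-en-3-yl acetate | O=C/C=C/C[C@H](OC(C)=O)CCc1ccc(O[Si](C)(C)C(C)(C)C)cc1 | intermediate
17 | (4S)-4-{(2R)-2-acetoxy-4-[4-(TBSO)phenyl]butyl}-2-hydroxy-7-methoxy-3,4-dihydro-2H-chromen-5-yl pivalate (C-2 epimers) | COc1cc(OC(=O)C(C)(C)C)c2c(c1)OC(O)C[C@@H]2C[C@H](OC(C)=O)CCc1ccc(O[Si](C)(C)C(C)(C)C)cc1 | intermediate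
18 | tert-butyldimethyl(phenoxy)silane | CC(C)(C)[Si](C)(C)Oc1ccccc1 | starting material
19 | (2R,4S)-4-{(2R)-2-acetoxy-4-[4-(TBSO)phenyl]butyl}-7-methoxy-2-[4-(TBSO)phenyl]-3,4-dihydro-2H-chromen-5-yl pivalate | COc1cc(OC(=O)C(C)(C)C)c2c(c1)O[C@@H](c1ccc(O[Si](C)(C)C(C)(C)C)cc1)C[C@@H]2C[C@H](OC(C)=O)CCc1ccc(O[Si](C)(C)C(C)(C)C)cc1 | intermediate
20 | 3-chloropropanoyl chloride | ClCCC(Cl)=O | starting material
21 | 8-(3-chloropropanoyl) derivative of 19, (2R,4S) | COc1cc(OC(=O)C(C)(C)C)c2c(c1C(=O)CCCl)O[C@@H](c1ccc(O[Si](C)(C)C(C)(C)C)cc1)C[C@@H]2C[C@H](OC(C)=O)CCc1ccc(O[Si](C)(C)C(C)(C)C)cc1 | intermediate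
22 | 4-iodophenol | Oc1ccc(I)cc1 | starting material
23 | 8-(prop-2-enoyl) derivative of 19, (2R,4S) | COc1cc(OC(=O)C(C)(C)C)c2c(c1C(=O)C=C)O[C@@H](c1ccc(O[Si](C)(C)C(C)(C)C)cc1)C[C@@H]2C[C@H](OC(C)=O)CCc1ccc(O[Si](C)(C)C(C)(C)C)cc1 | intermediate (not isolated)
24 | 8-[(2E)-3-(4-hydroxyphenyl)prop-2-enoyl] derivative of 19, (2R,4S) | COc1cc(OC(=O)C(C)(C)C)c2c(c1C(=O)/C=C/c1ccc(O)cc1)O[C@@H](c1ccc(O[Si](C)(C)C(C)(C)C)cc1)C[C@@H]2C[C@H](OC(C)=O)CCc1ccc(O[Si](C)(C)C(C)(C)C)cc1 | intermediate
25 | (2E)-1-{(2R,4S)-5-hydroxy-4-[(2R)-2-hydroxy-4-(4-hydroxyphenyl)butyl]-2-(4-hydroxyphenyl)-7-methoxy-3,4-dihydro-2H-chromen-8-yl}-3-(4-hydroxyphenyl)prop-2-en-1-one | COc1cc(O)c2c(c1C(=O)/C=C/c1ccc(O)cc1)O[C@@H](c1ccc(O)cc1)C[C@@H]2C[C@H](O)CCc1ccc(O)cc1 | target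

**Step count and risks**

Total step count: 13. Longest linear sequence: 10 steps (steps 4 to 13, from 7 to 25).

The three steps most likely to fail:

Step 10 (new arylation; risks are oligomerisation through ring A and poor para or trans selectivity). The fallback sets out from 17 and comes back at 19 and uses known chemistry only. The open hydroxy-aldehyde form of 17 is arylated with [4-(TBSO)phenyl]Ti(OiPr)3, made from 7 with Mg and then ClTi(OiPr)3; this reagent is aldehyde-selective in the presence of the esters. The product is 3-hydroxy-2-{(3R,5R)-5-acetoxy-1-hydroxy-1,7-bis[4-(TBSO)phenyl]heptan-3-yl}-5-methoxyphenyl pivalate F5, a mixture at the new carbinol carbon. Camphorsulfonic acid (5 mol%) in CH2Cl2 at 0 °C then ionises the silyloxybenzylic alcohol and the phenol oxygen closes the pyran ring under thermodynamic control to the 2,4-trans flavan 19.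

Step 9 (risks are attack at the other ortho carbon and moderate enantioselectivity with an unsymmetrical phenol). The fallback sets out from 3 and comes back at 17; regiochemistry is fixed by symmetry. Diol 3 is protected with MOMCl/i-Pr2NEt as 1-methoxy-3,5-bis(methoxymethoxy)benzene F1. Lithiation between the two MOM ethers with n-BuLi and quenching with 2-isopropoxy-4,4,5,5-tetramethyl-1,3,2-dioxaborolane gives 2-[4-methoxy-2,6-bis(methoxymethoxy)phenyl]-Bpin F2. Rhodium-catalysed asymmetric 1,4-addition of F2 to enal 16 ([RhCl(C2H4)2]2, chiral diene ligand, KOH, dioxane–H2O; Hayashi–Miyaura reaction) gives (3R,5S)-5-[4-methoxy-2,6-bis(methoxymethoxy)phenyl]-7-oxo-1-[4-(TBSO)phenyl]heptan-3-yl acetate F3. Aqueous HCl in THF removes both MOM groups and one phenol closes to (4S)-4-{(2R)-2-acetoxy-4-[4-(TBSO)phenyl]butyl}-7-methoxy-3,4-dihydro-2H-chromene-2,5-diol F4. PivCl/Et3N at −20 °C acylates the remaining phenol to give 17.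

Step 11 (risks are acylation at C-6 and acid-promoted opening of the benzylic ether). The fallback sets out from 19 and comes back at 23. NBS in CH2Cl2 at −78 °C brominates C-8 to give the (2R,4S) 8-bromo derivative of 19, F6. Carbonylative Stille coupling (Pd(PPh3)4, CO 1 atm, tributyl(vinyl)stannane, toluene, 80 °C) gives vinyl ketone 23, which enters the Heck reaction of step 12 directly.

**Further compounds**
F1 | step 9 | 1-methoxy-3,5-bis(methoxymethoxy)benzene | COCOc1cc(OC)cc(OCOC)c1
F2 | step 9 | 2-[4-methoxy-2,6-bis(methoxymethoxy)phenyl]-4,4,5,5-tetramethyl-1,3,2-dioxaborolane | COCOc1cc(OC)cc(OCOC)c1B1OC(C)(C)C(C)(C)O1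
F3 | step 9 | (3R,5S)-5-[4-methoxy-2,6-bis(methoxymethoxy)phenyl]-7-oxo-1-[4-(TBSO)phenyl]heptan-3-yl acetate | O=CC[C@@H](c1c(OCOC)cc(OC)cc1OCOC)C[C@H](OC(C)=O)CCc1ccc(O[Si](C)(C)C(C)(C)C)cc1
F4 | step 9 | (4S)-4-{(2R)-2-acetoxy-4-[4-(TBSO)phenyl]butyl}-7-methoxy-3,4-dihydro-2H-chromene-2,5-diol (C-2 epimers) | COc1cc(O)c2c(c1)OC(O)C[C@@H]2C[C@H](OC(C)=O)CCc1ccc(O[Si](C)(C)C(C)(C)C)cc1
F5 | step 10 | 3-hydroxy-2-{(3R,5R)-5-acetoxy-1-hydroxy-1,7-bis[4-(TBSO)phenyl]heptan-3-yl}-5-methoxyphenyl pivalate (C-1 epimers) | COc1cc(OC(=O)C(C)(C)C)c(c(O)c1)[C@H](CC(O)c1ccc(O[Si](C)(C)C(C)(C)C)cc1)C[C@H](OC(C)=O)CCc1ccc(O[Si](C)(C)C(C)(C)C)cc1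
F6 | step 11 | (2R,4S)-4-{(2R)-2-acetoxy-4-[4-(TBSO)phenyl]butyl}-8-bromo-7-methoxy-2-[4-(TBSO)phenyl]-3,4-dihydro-2H-chromen-5-yl pivalate | COc1cc(OC(=O)C(C)(C)C)c2c(c1Br)O[C@@H](c1ccc(O[Si](C)(C)C(C)(C)C)cc1)C[C@@H]2C[C@H](OC(C)=O)CCc1ccc(O[Si](C)(C)C(C)(C)C)cc1
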